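**Retrosynthetic overview**

1. The target is a (2S,4S)-7,3′,4′-trihydroxyflavan joined through C4 to C8′ of a (2′R,3′S)-catechin unit (primed locants = lower unit). All seven phenols are carried as benzyl ethers and released last; the 3′-OH comes from hydroboration of a flav-3-ene, anti to the C2′ aryl group.
2. The strategy rests on the lower pyran ring (O1′–C2′–C3′–C4′–C4a′–C8a′): its C4′–C4a′ bond ties the methylene C4′ to the only unsubstituted ortho carbon of the D-ring aryl ether, and C3′–C4′ can be carried as the alkyne of an aryl 1-arylpropargyl ether. This ring is closed by gold(I) 6-endo-dig hydroarylation.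
3. The O1′–C2′ bond, and with it the C2′ stereocentre, is made by copper-catalysed asymmetric propargylic etherification of the D-ring phenol.
4. The upper pyran ring (O1–C2 and C3–C4 bonds; C2 and C4 cis) comes from a chiral-acid-catalysed o-quinone-methide/styrene [4+2] cycloaddition. The quinone methide precursor is a benzhydrol made by aryllithium addition, which forms the C4–C8′ bond.
5. Ring order: upper pyran first (step 5), lower pyran second (step 10).

Key step: step 10

Remark on starting materials: 3,5-bis(benzyloxy)phenol, 4-benzyloxy-2-hydroxybenzaldehyde and 3,4-bis(benzyloxy)benzaldehyde are taken as catalogue compounds; each is otherwise one benzylation away from phloroglucinol, 2,4-dihydroxybenzaldehyde or 3,4-dihydroxybenzaldehyde.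

Remark on the chiral catalysts: in step 5 the catalyst enantiomer that delivers 11 is fixed by a first run. The sense of induction in step 9 is assumed by analogy with the parent reaction; if a first run shows the opposite sense, the enantiomeric ligand is used.

**Route**

Step 1
Reactants: 1 3,5-bis(benzyloxy)phenol
Product: 2 2-bromo-3,5-bis(benzyloxy)phenol
Conditions: NBS (1.0 equiv), i-Pr2NH (10 mol%), CH2Cl2, −78 → 0 °C
Reagents that add atoms: N-bromosuccinimide, O=C1CCC(=O)N1Br
Why: Electrophilic aromatic bromination of a phenol with NBS, in which amine-assisted delivery from the hydroxyl group and the lower hindrance of C2 (between OH and OBn) compared with C4 (between two OBn) should direct bromine ortho to the hydroxyl group, any 4-bromo isomer being removed by chromatography.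

Step 2
Reactants: 2 2-bromo-3,5-bis(benzyloxy)phenol
Product: 3 1-bromo-2,4-bis(benzyloxy)-6-(methoxymethoxy)benzene
Conditions: NaH (1.1 equiv), MOMCl (1.2 equiv), THF/DMF, 0 °C → rt
Reagents that add atoms: chloromethyl methyl ether, COCCl
Why: Williamson-type O-alkylation of the sodium phenoxide gives an acetal that tolerates the organolithium step and can later be removed without touching the benzyl ethers.

Step 3
Reactants: 3 1-bromo-2,4-bis(benzyloxy)-6-(methoxymethoxy)benzene; 4 4-benzyloxy-2-hydroxybenzaldehyde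
Product: 7 rac-(4-benzyloxy-2-hydroxyphenyl)[2,4-bis(benzyloxy)-6-(methoxymethoxy)phenyl]methanol, via aryllithium 5 (not isolated), via sodium phenolate 6 (not isolated)
Conditions: 3, n-BuLi (1.05 equiv), THF, −78 °C; then 6 [from 4, NaH (1.0 equiv), THF, 0 °C], −78 → 0 °C; aq. NH4Cl; chromatography on Et3N-deactivated silica
Reagents that add atoms: none
Why: Bromine–lithium exchange at −78 °C is faster than any attack on the benzyl or MOM ethers, and 1,2-addition of the aryllithium to the aldehyde, whose acidic phenol is masked beforehand as its sodium salt so that no aryllithium is lost to protonation, gives the racemic benzhydrol, whose configuration is irrelevant because the carbinol carbon becomes sp2 in step 5.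

Step 4
Reactants: 8 3,4-bis(benzyloxy)benzaldehyde
Product: 9 3,4-bis(benzyloxy)styrene
Conditions: Ph3PCH3Br (1.3 equiv), KOt-Bu (1.25 equiv), THF, 0 °C → rt
Reagents that add atoms: methyltriphenylphosphonium bromide, C[P+](c1ccccc1)(c1ccccc1)c1ccccc1.[Br-]
Why: Wittig methylenation of an aromatic aldehyde with the non-stabilised ylide, to which the benzyl ethers are inert.

Step 5
Reactants: 7 rac-(4-benzyloxy-2-hydroxyphenyl)[2,4-bis(benzyloxy)-6-(methoxymethoxy)phenyl]methanol; 9 3,4-bis(benzyloxy)styrene
Product: 11 (2S,4S)-7-benzyloxy-2-[3,4-bis(benzyloxy)phenyl]-4-[2,4-bis(benzyloxy)-6-(methoxymethoxy)phenyl]chroman, via o-quinone methide 10 (not isolated)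
Conditions: 3,3′-bis(2,4,6-triisopropylphenyl)-H8-BINOL N-triflylphosphoramide (5 mol%, enantiomer chosen for the 2S,4S configuration of 11), 9 (1.5 equiv), 4 Å MS, PhMe, −40 → −20 °C
Reagents that add atoms: none
Why: Chiral Brønsted acid-catalysed dehydration of the o-hydroxybenzhydrol gives the o-quinone methide 10 hydrogen-bonded to the chiral counter-anion, and its inverse-electron-demand hetero-Diels–Alder reaction with the electron-rich styrene 9 (CH2 terminus to the methine carbon, oxygen to the benzylic carbon) through an endo transition state should give the 2,4-cis chroman, the catalyst selecting the face of the quinone methide and so fixing C4 as S and, through the cis relationship, C2 as S.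

Step 6
Reactants: 11 (2S,4S)-7-benzyloxy-2-[3,4-bis(benzyloxy)phenyl]-4-[2,4-bis(benzyloxy)-6-(methoxymethoxy)phenyl]chroman
Product: 12 3,5-bis(benzyloxy)-2-{(2S,4S)-7-benzyloxy-2-[3,4-bis(benzyloxy)phenyl]chroman-4-yl}phenol
Conditions: conc. HCl (5 equiv), MeOH/THF (1:1), rt → 40 °C
Reagents that add atoms: none
Why: Acid-catalysed acetal exchange with methanol removes the MOM group, while the benzyl ethers and the C4–aryl bond of this 5-deoxy flavan, which is far less prone to acid cleavage than that of 5-oxygenated flavans, should persist.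

Step 7
Reactants: 8 3,4-bis(benzyloxy)benzaldehyde
Product: 13 rac-1-[3,4-bis(benzyloxy)phenyl]prop-2-yn-1-ol
Conditions: ethynylmagnesium bromide (1.3 equiv), THF, 0 °C; aq. NH4Cl
Reagents that add atoms: ethynylmagnesium bromide, C#C[Mg]Br
Why: 1,2-Addition of an alkynyl Grignard reagent to an aromatic aldehyde; the alcohol is made racemic on purpose because the copper step is stereoconvergent.

Step 8
Reactants: 13 rac-1-[3,4-bis(benzyloxy)phenyl]prop-2-yn-1-ol
Product: 14 rac-1-[3,4-bis(benzyloxy)phenyl]prop-2-yn-1-yl acetate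
Conditions: Ac2O (1.5 equiv), Et3N (2 equiv), DMAP (5 mol%), CH2Cl2, 0 °C
Reagents that add atoms: acetic anhydride, CC(=O)OC(C)=O
Why: DMAP-catalysed acylation of a secondary alcohol turns the hydroxyl group into the leaving group needed for copper–allenylidene formation.

Step 9
Reactants: 12 3,5-bis(benzyloxy)-2-{(2S,4S)-7-benzyloxy-2-[3,4-bis(benzyloxy)phenyl]chroman-4-yl}phenol; 14 rac-1-[3,4-bis(benzyloxy)phenyl]prop-2-yn-1-yl acetate
Product: 15 (2S,4S)-7-benzyloxy-2-[3,4-bis(benzyloxy)phenyl]-4-{2,4-bis(benzyloxy)-6-[(1S)-1-(3,4-bis(benzyloxy)phenyl)prop-2-yn-1-yloxy]phenyl}chroman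
Conditions: Cu(OTf)·½C6H6 (5 mol%), 2,6-bis[(4R)-4-phenyl-2-oxazolin-2-yl]pyridine (10 mol%), i-Pr2NEt (1.5 equiv), 14 (1.5 equiv), CH2Cl2, −20 °C
Reagents that add atoms: none
Why: Copper-catalysed asymmetric propargylic substitution (etherification of a propargylic ester with a phenol): both enantiomers of 14 converge on one copper–allenylidene complex bound to the chiral pybox ligand, and attack of the phenoxide of 12 on the γ-carbon from the face left open by the ligand should set the new centre C2′ as S under catalyst control, the terminal alkyne that this mechanism requires being the one needed in the key step.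

Step 10
Reactants: 15 (2S,4S)-7-benzyloxy-2-[3,4-bis(benzyloxy)phenyl]-4-{2,4-bis(benzyloxy)-6-[(1S)-1-(3,4-bis(benzyloxy)phenyl)prop-2-yn-1-yloxy]phenyl}chroman
Product: 16 (2S,4S)-7-benzyloxy-2-[3,4-bis(benzyloxy)phenyl]-4-{(2S)-5,7-bis(benzyloxy)-2-[3,4-bis(benzyloxy)phenyl]-2H-chromen-8-yl}chroman
Conditions: Ph3PAuNTf2 (5 mol%), 2,6-di-tert-butylpyridine (10 mol%), CH2Cl2 (0.05 M), 0 °C → rt, dark
Reagents that add atoms: none
Why: The cationic gold(I) centre binds the terminal alkyne of 15 and makes its CH terminus electrophilic; the D ring attacks through its only unsubstituted ortho carbon (the future C4a′, ortho to O1′ and to the 5′-benzyloxy group and para to the 7′-benzyloxy group), and rearomatisation followed by protodeauration of the vinylgold species releases the 2H-chromene 16. The closest known reaction type is the gold(I)- or platinum-catalysed cycloisomerisation (intramolecular alkyne hydroarylation) of aryl propargyl ethers to 2H-chromenes. The lower pyran ring closes in the 6-endo-dig mode, forming the C4′–C4a′ bond, with both alkyne carbons ending inside the ring as C3′=C4′. No stereocentre is created; the sp3 carbon C2′ is a spectator of this Friedel–Crafts-type pathway and should keep its S configuration, in contrast to a thermal Claisen sequence, which passes through an sp2 stage at that carbon. The step needs site selectivity (secured by the single free ortho position, which three flanking oxygen substituents make the most nucleophilic carbon within reach), 6-endo over 5-exo closure (secured by the geometry of the O–C–C≡C tether on a terminal alkyne) and π-activation in preference to ionisation of the p-benzyloxybenzylic C–O bond (secured by the weakly Lewis acidic phosphine–gold triflimide, the pyridine buffer, low temperature and exclusion of light).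

Step 11
Reactants: 16 (2S,4S)-7-benzyloxy-2-[3,4-bis(benzyloxy)phenyl]-4-{(2S)-5,7-bis(benzyloxy)-2-[3,4-bis(benzyloxy)phenyl]-2H-chromen-8-yl}chroman
Product: 18 (2R,3S)-5,7-bis(benzyloxy)-8-{(2S,4S)-7-benzyloxy-2-[3,4-bis(benzyloxy)phenyl]chroman-4-yl}-2-[3,4-bis(benzyloxy)phenyl]chroman-3-ol, via 3′-boryl flavan 17 (not isolated)
Conditions: BH3·THF (3 equiv), THF, 0 °C → rt; then 3 M NaOH, 30% H2O2, 0 °C → rt
Reagents that add atoms: hydrogen peroxide, OO; borane–tetrahydrofuran, B.C1CCOC1
Why: Hydroboration–oxidation of a flav-3-ene: boron (carried only in the unisolated 17) adds to C3′ (distal to the electron-rich D ring and next to the inductively withdrawing C2′–O bond) in a syn fashion on the face opposite to the C2′ aryl group, and oxidation with retention places the 3′-hydroxyl anti to that aryl group, which sets C3′ as S (2′,3′-trans, the catechin configuration).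

Step 12
Reactants: 18 (2R,3S)-5,7-bis(benzyloxy)-8-{(2S,4S)-7-benzyloxy-2-[3,4-bis(benzyloxy)phenyl]chroman-4-yl}-2-[3,4-bis(benzyloxy)phenyl]chroman-3-ol
Product: 19 (2R,3S)-2-(3,4-dihydroxyphenyl)-8-[(2S,4S)-2-(3,4-dihydroxyphenyl)-7-hydroxychroman-4-yl]chroman-3,5,7-triol (CNP0227165.3)
Conditions: H2 (1 atm), 20% Pd(OH)2/C, THF/MeOH (1:1), rt; filtration under argon, lyophilisation
Reagents that add atoms: none
Why: Palladium-catalysed hydrogenolysis cleaves all seven benzyl ethers under neutral conditions that should leave the flavan C–O bonds and the four stereocentres untouched.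

**Compound list**

1 | 3,5-bis(benzyloxy)phenol | Oc1cc(OCc2ccccc2)cc(OCc2ccccc2)c1 | starting material
2 | 2-bromo-3,5-bis(benzyloxy)phenol | Oc1cc(OCc2ccccc2)cc(OCc2ccccc2)c1Br | intermediate
3 | 1-bromo-2,4-bis(benzyloxy)-6-(methoxymethoxy)benzene | COCOc1cc(OCc2ccccc2)cc(OCc2ccccc2)c1Br | intermediate
4 | 4-benzyloxy-2-hydroxybenzaldehyde | O=Cc1ccc(OCc2ccccc2)cc1O | starting material
5 | [2,4-bis(benzyloxy)-6-(methoxymethoxy)phenyl]lithium | [Li]c1c(OCOC)cc(OCc2ccccc2)cc1OCc1ccccc1 | intermediate (not isolated)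
6 | sodium 5-benzyloxy-2-formylphenolate | [Na+].[O-]c1cc(OCc2ccccc2)ccc1C=O | intermediate (not isolated)
7 | rac-(4-benzyloxy-2-hydroxyphenyl)[2,4-bis(benzyloxy)-6-(methoxymethoxy)phenyl]methanol | OC(c1ccc(OCc2ccccc2)cc1O)c1c(OCOC)cc(OCc2ccccc2)cc1OCc1ccccc1 | intermediate
8 | 3,4-bis(benzyloxy)benzaldehyde | O=Cc1ccc(OCc2ccccc2)c(OCc2ccccc2)c1 | starting material
9 | 3,4-bis(benzyloxy)styrene | C=Cc1ccc(OCc2ccccc2)c(OCc2ccccc2)c1 | intermediate
10 | 3-benzyloxy-6-{[2,4-bis(benzyloxy)-6-(methoxymethoxy)phenyl]methylidene}cyclohexa-2,4-dien-1-one (o-quinone methide) | O=C1C=C(OCc2ccccc2)C=CC1=Cc1c(OCOC)cc(OCc2ccccc2)cc1OCc1ccccc1 | intermediate (not isolated)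
11 | (2S,4S)-7-benzyloxy-2-[3,4-bis(benzyloxy)phenyl]-4-[2,4-bis(benzyloxy)-6-(methoxymethoxy)phenyl]chroman | c9ccccc9COc1ccc2c(c1)O[C@H](c1ccc(OCc9ccccc9)c(OCc9ccccc9)c1)C[C@@H]2c1c(OCc9ccccc9)cc(OCc9ccccc9)cc1OCOC | intermediate
12 | 3,5-bis(benzyloxy)-2-{(2S,4S)-7-benzyloxy-2-[3,4-bis(benzyloxy)phenyl]chroman-4-yl}phenol | c9ccccc9COc1ccc2c(c1)O[C@H](c1ccc(OCc9ccccc9)c(OCc9ccccc9)c1)C[C@@H]2c1c(OCc9ccccc9)cc(OCc9ccccc9)cc1O | intermediate
13 | rac-1-[3,4-bis(benzyloxy)phenyl]prop-2-yn-1-ol | C#CC(O)c1ccc(OCc2ccccc2)c(OCc2ccccc2)c1 | intermediate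
14 | rac-1-[3,4-bis(benzyloxy)phenyl]prop-2-yn-1-yl acetate | C#CC(OC(C)=O)c1ccc(OCc2ccccc2)c(OCc2ccccc2)c1 | intermediate
15 | (2S,4S)-7-benzyloxy-2-[3,4-bis(benzyloxy)phenyl]-4-{2,4-bis(benzyloxy)-6-[(1S)-1-(3,4-bis(benzyloxy)phenyl)prop-2-yn-1-yloxy]phenyl}chroman | c9ccccc9COc1ccc2c(c1)O[C@H](c1ccc(OCc9ccccc9)c(OCc9ccccc9)c1)C[C@@H]2c1c(OCc9ccccc9)cc(OCc9ccccc9)cc1O[C@H](c1ccc(OCc9ccccc9)c(OCc9ccccc9)c1)C#C | intermediate
16 | (2S,4S)-7-benzyloxy-2-[3,4-bis(benzyloxy)phenyl]-4-{(2S)-5,7-bis(benzyloxy)-2-[3,4-bis(benzyloxy)phenyl]-2H-chromen-8-yl}chroman | c9ccccc9COc1ccc2c(c1)O[C@H](c1ccc(OCc9ccccc9)c(OCc9ccccc9)c1)C[C@@H]2c1c(OCc9ccccc9)cc(OCc9ccccc9)c2c1O[C@H](c1ccc(OCc9ccccc9)c(OCc9ccccc9)c1)C=C2 | intermediate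
17 | (2S,3S)-3-boranyl-5,7-bis(benzyloxy)-8-{(2S,4S)-7-benzyloxy-2-[3,4-bis(benzyloxy)phenyl]chroman-4-yl}-2-[3,4-bis(benzyloxy)phenyl]chroman (boron trans to the C2′ aryl group) | c9ccccc9COc1ccc2c(c1)O[C@H](c1ccc(OCc9ccccc9)c(OCc9ccccc9)c1)C[C@@H]2c1c(OCc9ccccc9)cc(OCc9ccccc9)c2c1O[C@H](c1ccc(OCc9ccccc9)c(OCc9ccccc9)c1)[C@@H](B)C2 | intermediate (not isolated)
18 | (2R,3S)-5,7-bis(benzyloxy)-8-{(2S,4S)-7-benzyloxy-2-[3,4-bis(benzyloxy)phenyl]chroman-4-yl}-2-[3,4-bis(benzyloxy)phenyl]chroman-3-ol | c9ccccc9COc1ccc2c(c1)O[C@H](c1ccc(OCc9ccccc9)c(OCc9ccccc9)c1)C[C@@H]2c1c(OCc9ccccc9)cc(OCc9ccccc9)c2c1O[C@H](c1ccc(OCc9ccccc9)c(OCc9ccccc9)c1)[C@@H](O)C2 | intermediate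
19 | (2R,3S)-2-(3,4-dihydroxyphenyl)-8-[(2S,4S)-2-(3,4-dihydroxyphenyl)-7-hydroxychroman-4-yl]chroman-3,5,7-triol (CNP0227165.3) | Oc1ccc2c(c1)O[C@H](c1ccc(O)c(O)c1)C[C@@H]2c1c(O)cc(O)c2c1O[C@H](c1ccc(O)c(O)c1)[C@@H](O)C2 | target

**Totals**

Total step count: 12 steps. Longest linear sequence: 9 steps (1 → 2 → 3 → 7 → 11 → 12 → 15 → 16 → 18 → 19; steps 1, 2, 3, 5, 6, 9, 10, 11, 12).

**Three steps most likely to fail**

The key step, step 10, carries the highest risk. The cationic gold centre or adventitious acid may ionise the p-benzyloxybenzylic propargylic C–O bond, which would scramble C2′ or transfer the propargyl group to carbon; 5-exo closure may also compete. The fallback sets out from 15 and closes the ring without any Lewis acid. Heating in N,N-diethylaniline at about 170 °C should drive the aryl propargyl Claisen rearrangement onto the free ortho carbon, followed by enolisation, 1,5-hydrogen shift and oxa-6π electrocyclisation. Because C2′ passes through an sp2 stage, 16 should form together with its C2′ epimer (2S,4S)-7-benzyloxy-2-[3,4-bis(benzyloxy)phenyl]-4-{(2R)-5,7-bis(benzyloxy)-2-[3,4-bis(benzyloxy)phenyl]-2H-chromen-8-yl}chroman F1. The epimer F1 is removed by chromatography (preparative HPLC if required), and the route is rejoined at 16.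

Second in risk is step 5. The di-ortho-substituted aryl group on the quinone methide may erode enantiofacial control, the strong acid may oligomerise the electron-rich styrene, or the MOM group may be lost before the cycloaddition. The fallback sets out from 7 and 9 and gives up catalyst control. An achiral acid (diphenyl phosphate, 10 mol%, CH2Cl2, 0 °C) should give the cis chroman as a racemate, that is 11 together with its enantiomer (2R,4R)-7-benzyloxy-2-[3,4-bis(benzyloxy)phenyl]-4-[2,4-bis(benzyloxy)-6-(methoxymethoxy)phenyl]chroman F2. The enantiomer F2 is removed by preparative chromatography on a chiral stationary phase, and the (2S,4S) enantiomer re-enters the route at 11.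

Third is step 9. The phloroglucinol-type ring may be propargylated at carbon instead of oxygen, the ortho-substituted phenol may react slowly, or catalyst and substrate may be mismatched in face selectivity. The fallback sets out from 13 and 12 and puts the configuration into the electrophile. Lipase-mediated kinetic resolution of 13 (Novozym 435, vinyl acetate, MTBE) is expected by the Kazlauskas rule to acylate the R enantiomer, giving (1R)-1-[3,4-bis(benzyloxy)phenyl]prop-2-yn-1-yl acetate F3, which is separated from the unreacted S alcohol. Methanolysis of F3 (K2CO3, MeOH, 0 °C) should give (1R)-1-[3,4-bis(benzyloxy)phenyl]prop-2-yn-1-ol F4. Mitsunobu etherification of phenol 12 with F4 (PPh3, DIAD, toluene, 0 °C) should proceed with inversion and comes back to the route at 15.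

**Further compounds**

F1 | step 10 | (2S,4S)-7-benzyloxy-2-[3,4-bis(benzyloxy)phenyl]-4-{(2R)-5,7-bis(benzyloxy)-2-[3,4-bis(benzyloxy)phenyl]-2H-chromen-8-yl}chroman | c9ccccc9COc1ccc2c(c1)O[C@H](c1ccc(OCc9ccccc9)c(OCc9ccccc9)c1)C[C@@H]2c1c(OCc9ccccc9)cc(OCc9ccccc9)c2c1O[C@@H](c1ccc(OCc9ccccc9)c(OCc9ccccc9)c1)C=C2
F2 | step 5 | (2R,4R)-7-benzyloxy-2-[3,4-bis(benzyloxy)phenyl]-4-[2,4-bis(benzyloxy)-6-(methoxymethoxy)phenyl]chroman | c9ccccc9COc1ccc2c(c1)O[C@@H](c1ccc(OCc9ccccc9)c(OCc9ccccc9)c1)C[C@H]2c1c(OCc9ccccc9)cc(OCc9ccccc9)cc1OCOC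
F3 | step 9 | (1R)-1-[3,4-bis(benzyloxy)phenyl]prop-2-yn-1-yl acetate | CC(=O)O[C@@H](c1ccc(OCc2ccccc2)c(OCc2ccccc2)c1)C#C
F4 | step 9 | (1R)-1-[3,4-bis(benzyloxy)phenyl]prop-2-yn-1-ol | O[C@@H](c1ccc(OCc2ccccc2)c(OCc2ccccc2)c1)C#C
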